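**Retrosynthetic overview** (terpenoid numbering: ring A = C1–C5, C10; ring B = C5–C10; C11 = CH2O on C9; C12 = exocyclic CH2 on C8)
1. Target 15 ⇒ acetylation of O-3 and Mitsunobu etherification of C11–OH with commercial isofraxidin 13 ⇒ diol 12 ⇒ methylenation of the C8 ketone of 11.
2. Ketone 11 ⇒ one-flask, three-component ring enlargement of cis-hydrindan-8-one 7 with CH2Br2 (becomes C9) and CH2O (becomes C11). Ring B is present in 7 as the five-membered ring C5–C6–C7–C8–C10, and C9 is inserted between C8 and C10.
3. Enabling feature: the C8 carbonyl next to quaternary C10 in the cis-fused hydrindanone. C8 accepts the carbenoid carbon, C10 is the migrating atom, and the resulting C8=C9 enolate takes C11 on the convex face defined by H-5 and CH3-10.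
4. 7 ⇒ commercial (R)-enedione 1 (ring A and C10 bought): cis ring fusion by hydrogenation, gem-dimethyl at C4 by alkylation, C3 by CBS reduction.
5. Ring order: ring A (in 1) → ring B as a five-membered ring (in 1) → ring B six-membered (step 6) → coumarin attached last.

Key step: step 6

Assumption (stereochemistry read literally from the SMILES): H-5, CH3-10 and C11 lie on one face (cis-fused decalin) and the 3-acetoxy group on the other; absolute configuration 3S,5R,9R,10R, which corresponds to the (R) series of the bicyclic enedione.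

**Step 1**
Reactants: 1 (7aR)-7a-methyl-2,3,7,7a-tetrahydro-1H-indene-1,5(6H)-dione
Product: 2 (7a'R)-7a'-methyl-2',3',7',7a'-tetrahydrospiro[[1,3]dioxolane-2,1'-inden]-5'(6'H)-one
Conditions: TMSOCH2CH2OTMS, TMSOTf (cat.), CH2Cl2, −78 to −20 °C
Reagents that add atoms: 1,2-bis(trimethylsilyloxy)ethane, C[Si](C)(C)OCCO[Si](C)(C)C
Why: TMSOTf-catalysed ketalization with the bis-silyl ether should be selective for the saturated C8 ketone, because the conjugated C3 carbonyl is much less prone to oxocarbenium formation at low temperature; no stereocentre is touched.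

**Step 2**
Reactants: 2 (7a'R)-7a'-methyl-2',3',7',7a'-tetrahydrospiro[[1,3]dioxolane-2,1'-inden]-5'(6'H)-one
Product: 3 (3a'S,7a'R)-7a'-methylhexahydrospiro[[1,3]dioxolane-2,1'-inden]-5'(4'H)-one
Conditions: H2 (1 atm), Pd/C, EtOAc, rt
Reagents that add atoms: none
Why: Heterogeneous hydrogenation of 7a-methylhydrindenones of this type is expected to deliver hydrogen to C4=C5 on the face of the angular methyl group, which sets H-5 cis to CH3-10 (cis-fused hydrindanone).

**Step 3**
Reactants: 3 (3a'S,7a'R)-7a'-methylhexahydrospiro[[1,3]dioxolane-2,1'-inden]-5'(4'H)-one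
Product: 5 (3a'S,7a'R)-4',4',7a'-trimethylhexahydrospiro[[1,3]dioxolane-2,1'-inden]-5'(4'H)-one, via 4-monomethyl ketone 4 (not isolated)
Conditions: KOtBu (2.3 equiv), MeI, t-BuOH/THF, 0 °C to rt
Reagents that add atoms: iodomethane, CI
Why: Under equilibrating conditions the cis-fused 3-ketone should enolize toward C4 (ring-fusion side, as in cis-fused 10-methyl-3-decalones), and after the first C-methylation the more substituted enolate again lies at C4, so both methyl groups enter there by enolate alkylation; the transient C4 centre of 4 disappears in 5.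

**Step 4**
Reactants: 5 (3a'S,7a'R)-4',4',7a'-trimethylhexahydrospiro[[1,3]dioxolane-2,1'-inden]-5'(4'H)-one
Product: 6 (3a'S,5'S,7a'R)-4',4',7a'-trimethyloctahydrospiro[[1,3]dioxolane-2,1'-inden]-5'-ol
Conditions: (R)-2-methyl-CBS-oxazaborolidine (0.2 equiv), BH3·SMe2, THF, −20 to 0 °C; then MeOH
Reagents that add atoms: none
Why: CBS reduction, in which the catalyst distinguishes the quaternary C4 side from the C2 methylene side and the (R) catalyst should give the (3S) alcohol; this is also the sense expected for hydride approach on the convex face of the cis-fused bicycle (OH trans to CH3-10).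

**Step 5**
Reactants: 6 (3a'S,5'S,7a'R)-4',4',7a'-trimethyloctahydrospiro[[1,3]dioxolane-2,1'-inden]-5'-ol
Product: 7 (3aS,5S,7aR)-5-hydroxy-4,4,7a-trimethyloctahydro-1H-inden-1-one
Conditions: 1 M HCl, THF, rt
Reagents that add atoms: water, O
Why: Acid hydrolysis of the dioxolane frees the C8 ketone; C10 is quaternary and C5 is not enolizable from C8, so no stereocentre can epimerize.

**Step 6**
Reactants: 7 (3aS,5S,7aR)-5-hydroxy-4,4,7a-trimethyloctahydro-1H-inden-1-one
Product: 11 (1R,4aR,6S,8aR)-6-hydroxy-1-(hydroxymethyl)-5,5,8a-trimethyloctahydronaphthalen-2(1H)-one, via dilithium dibromomethyl carbinolate 8 (not isolated), via lithium bromocarbenoid 9 (not isolated), via ring-enlarged dilithium enolate 10 (not isolated)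
Conditions: CH2Br2 (1.3 equiv), lithium 2,2,6,6-tetramethylpiperidide (LiTMP, 2.4 equiv), THF, −78 °C; then n-BuLi (1.6 equiv), −95 to −20 °C; then CH2O (gas, excess), −78 °C; then H2O
Reagents that add atoms: dibromomethane, BrCBr; formaldehyde, C=O
Why: Dibromomethyllithium (from CH2Br2 and LiTMP) adds to the C8 carbonyl of 7 to give carbinolate 8, and bromine–lithium exchange with n-BuLi gives the β-oxido carbenoid 9, in which the C8–C10 bond migrates to the carbenoid carbon C9 with loss of LiBr; the C8=C9 lithium enolate 10 that results then adds to formaldehyde to form the C9–C11 bond. No ring is closed by cyclization: ring B grows from five to six members by this 1,2-shift (one-carbon ring enlargement). The closest known reaction type is the β-oxido carbenoid ring enlargement of cycloalkanones with dibromomethyllithium, whose regiodefined lithium enolate is here intercepted in the same flask as in an ordinary aldol hydroxymethylation. The step needs migration of C10 and not of C7: the more substituted, more electron-rich α-carbon is the better migrating group toward the electron-poor carbenoid carbon, and the shift relieves the congestion of the C8–C10 bond between a quaternary centre and the fully substituted carbinol carbon. The only new stereocentre, C9, is set in the aldol step by the cis ring fusion: formaldehyde should enter on the convex face of enolate 10 (the face of H-5 and CH3-10), because the concave face is covered by C4 and its methyl groups, which places C11 cis to CH3-10 as required. The C8 configuration of 8 is of no consequence, since C8 returns to sp2, and the C3 lithium alkoxide is a spectator.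

**Step 7**
Reactants: 11 (1R,4aR,6S,8aR)-6-hydroxy-1-(hydroxymethyl)-5,5,8a-trimethyloctahydronaphthalen-2(1H)-one
Product: 12 (2S,4aR,5R,8aR)-5-(hydroxymethyl)-1,1,4a-trimethyl-6-methylidenedecahydronaphthalen-2-ol
Conditions: Zn, CH2Br2, TiCl4, THF/CH2Cl2, 0 °C to rt
Reagents that add atoms: dibromomethane, BrCBr
Why: Takai–Lombardo methylenation with the non-basic gem-dimetallic reagent should convert the hindered, enolizable C8 ketone into the exocyclic methylene without epimerizing C9 or triggering retro-aldol cleavage, and free hydroxyl groups are tolerated with excess reagent.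

**Step 8**
Reactants: 12 (2S,4aR,5R,8aR)-5-(hydroxymethyl)-1,1,4a-trimethyl-6-methylidenedecahydronaphthalen-2-ol; 13 isofraxidin (7-hydroxy-6,8-dimethoxy-2H-chromen-2-one)
Product: 14 7-{[(1R,4aR,6S,8aR)-6-hydroxy-5,5,8a-trimethyl-2-methylidenedecahydronaphthalen-1-yl]methoxy}-6,8-dimethoxy-2H-chromen-2-one
Conditions: PPh3, DIAD, THF, 0 °C to rt
Reagents that add atoms: none
Why: Mitsunobu etherification, in which only the primary C11–OH is activated (the secondary C3–OH next to the gem-dimethyl carbon is inert) and the acidic phenol displaces the oxyphosphonium group at the CH2 carbon, so no stereocentre is involved.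

**Step 9**
Reactants: 14 7-{[(1R,4aR,6S,8aR)-6-hydroxy-5,5,8a-trimethyl-2-methylidenedecahydronaphthalen-1-yl]methoxy}-6,8-dimethoxy-2H-chromen-2-one
Product: 15 [(2S,4aR,5R,8aR)-5-{[(6,8-dimethoxy-2-oxo-2H-chromen-7-yl)oxy]methyl}-1,1,4a-trimethyl-6-methylidenedecahydronaphthalen-2-yl] acetate (target)
Conditions: Ac2O, pyridine, DMAP (cat.), CH2Cl2, rt
Reagents that add atoms: acetic anhydride, CC(=O)OC(C)=O
Why: DMAP-catalysed O-acylation of the hindered secondary alcohol proceeds with retention at C3 and leaves the lactone, the aryl ether and the exocyclic alkene untouched.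

**Compound list**
1 | (7aR)-7a-methyl-2,3,7,7a-tetrahydro-1H-indene-1,5(6H)-dione (commercial in both enantiomeric forms) | O=C1CCC2=CC(=O)CC[C@]21C | starting material
2 | (7a'R)-7a'-methyl-2',3',7',7a'-tetrahydrospiro[[1,3]dioxolane-2,1'-inden]-5'(6'H)-one (C8 ethylene ketal) | O1CCOC13CCC2=CC(=O)CC[C@]23C | intermediate
3 | (3a'S,7a'R)-7a'-methylhexahydrospiro[[1,3]dioxolane-2,1'-inden]-5'(4'H)-one (H-5 and CH3-10 cis) | O1CCOC13CC[C@H]2CC(=O)CC[C@]23C | intermediate
4 | (3a'S,4'S,7a'R)-4',7a'-dimethylhexahydrospiro[[1,3]dioxolane-2,1'-inden]-5'(4'H)-one (methyl drawn on the convex face; C4 epimerizable) | O1CCOC13CC[C@H]2[C@H](C)C(=O)CC[C@]23C | intermediate (not isolated)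
5 | (3a'S,7a'R)-4',4',7a'-trimethylhexahydrospiro[[1,3]dioxolane-2,1'-inden]-5'(4'H)-one | O1CCOC13CC[C@H]2C(C)(C)C(=O)CC[C@]23C | intermediate
6 | (3a'S,5'S,7a'R)-4',4',7a'-trimethyloctahydrospiro[[1,3]dioxolane-2,1'-inden]-5'-ol | O1CCOC13CC[C@H]2C(C)(C)[C@@H](O)CC[C@]23C | intermediate
7 | (3aS,5S,7aR)-5-hydroxy-4,4,7a-trimethyloctahydro-1H-inden-1-one | O=C1CC[C@H]2C(C)(C)[C@@H](O)CC[C@]21C | intermediate
8 | dilithium (1S,3aS,5S,7aR)-1-(dibromomethyl)-4,4,7a-trimethyloctahydro-1H-indene-1,5-diolate (CHBr2 drawn on the face of CH3-10; C8 configuration is lost later) | [Li]O[C@@]1(C(Br)Br)CC[C@H]2C(C)(C)[C@@H](O[Li])CC[C@]21C | intermediate (not isolated)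
9 | dilithium (1S,3aS,5S,7aR)-1-[bromo(lithio)methyl]-4,4,7a-trimethyloctahydro-1H-indene-1,5-diolate (β-oxido carbenoid; carbenoid carbon configurationally labile) | [Li]O[C@@]1(C([Li])Br)CC[C@H]2C(C)(C)[C@@H](O[Li])CC[C@]21C | intermediate (not isolated)
10 | dilithium (4aR,6S,8aR)-5,5,8a-trimethyl-3,4,4a,5,6,7,8,8a-octahydronaphthalene-2,6-diolate (C8=C9 enolate and C3 alkoxide) | [Li]OC=1CC[C@H]2C(C)(C)[C@@H](O[Li])CC[C@@]2(C)C=1 | intermediate (not isolated)
11 | (1R,4aR,6S,8aR)-6-hydroxy-1-(hydroxymethyl)-5,5,8a-trimethyloctahydronaphthalen-2(1H)-one | O=C1CC[C@H]2C(C)(C)[C@@H](O)CC[C@@]2(C)[C@@H]1CO | intermediate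
12 | (2S,4aR,5R,8aR)-5-(hydroxymethyl)-1,1,4a-trimethyl-6-methylidenedecahydronaphthalen-2-ol | C=C1CC[C@H]2C(C)(C)[C@@H](O)CC[C@@]2(C)[C@@H]1CO | intermediate
13 | isofraxidin (7-hydroxy-6,8-dimethoxy-2H-chromen-2-one) | Oc1c(OC)cc2ccc(=O)oc2c1OC | starting material
14 | 7-{[(1R,4aR,6S,8aR)-6-hydroxy-5,5,8a-trimethyl-2-methylidenedecahydronaphthalen-1-yl]methoxy}-6,8-dimethoxy-2H-chromen-2-one | C=C1CC[C@H]2C(C)(C)[C@@H](O)CC[C@@]2(C)[C@@H]1COc1c(OC)cc2ccc(=O)oc2c1OC | intermediate
15 | [(2S,4aR,5R,8aR)-5-{[(6,8-dimethoxy-2-oxo-2H-chromen-7-yl)oxy]methyl}-1,1,4a-trimethyl-6-methylidenedecahydronaphthalen-2-yl] acetate | C=C1CC[C@H]2C(C)(C)[C@@H](OC(C)=O)CC[C@@]2(C)[C@@H]1COc1c(OC)cc2ccc(=O)oc2c1OC | target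

**Step count and risks**
Total step count: 9. Longest linear sequence: 9 steps (1 → 15); isofraxidin 13 enters in step 8.

Steps most likely to fail:

1. Step 6. Addition of dibromomethyllithium may lose to enolization of the hindered C8 ketone. In the carbenoid the C7 methylene may migrate in place of C10. The enolate may be hydroxymethylated a second time after proton transfer.

2. Step 3. Regiocontrol may be lost under equilibrating conditions: alkylation may spill over to C2 or stop at the monomethyl stage. Fallback, from 3 and back at 5: iodotrimethylsilane and hexamethyldisilazane give the thermodynamic enol ether (3a'S,7a'R)-7a'-methyl-5'-(trimethylsilyloxy)-2',3',3a',6',7',7a'-hexahydrospiro[[1,3]dioxolane-2,1'-indene] F1, which is purified, cleaved with MeLi to the regiodefined lithium enolate and methylated with MeI to give 4 (here isolated). The same two operations through the tetrasubstituted enol ether (3a'S,7a'R)-4',7a'-dimethyl-5'-(trimethylsilyloxy)-2',3',3a',6',7',7a'-hexahydrospiro[[1,3]dioxolane-2,1'-indene] F2 give 5. Regiochemistry is thus fixed and checked at the enol ether stage and each methyl group is introduced in a separate, stoichiometric alkylation.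

3. Step 8. Substitution at the β-branched C11 by the di-ortho-substituted phenol may be slow. The oxyphosphonium intermediate may instead ionize with participation of the C8=C12 double bond or be consumed by the hydrazide. Fallback, from 12 and back at 14: Tf2O and 2,6-lutidine in CH2Cl2 at −78 °C convert the primary hydroxyl selectively into [(1R,4aR,6S,8aR)-6-hydroxy-5,5,8a-trimethyl-2-methylidenedecahydronaphthalen-1-yl]methyl trifluoromethanesulfonate F3, which is displaced without isolation by the cesium phenoxide of 13 (Cs2CO3, DMF, 0 °C to rt) to give 14.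

**Further compounds**
F1 | step 3 | (3a'S,7a'R)-7a'-methyl-5'-(trimethylsilyloxy)-2',3',3a',6',7',7a'-hexahydrospiro[[1,3]dioxolane-2,1'-indene] | O1CCOC13CC[C@H]2C=C(O[Si](C)(C)C)CC[C@]23C
F2 | step 3 | (3a'S,7a'R)-4',7a'-dimethyl-5'-(trimethylsilyloxy)-2',3',3a',6',7',7a'-hexahydrospiro[[1,3]dioxolane-2,1'-indene] | O1CCOC13CC[C@H]2C(C)=C(O[Si](C)(C)C)CC[C@]23C
F3 | step 8 | [(1R,4aR,6S,8aR)-6-hydroxy-5,5,8a-trimethyl-2-methylidenedecahydronaphthalen-1-yl]methyl trifluoromethanesulfonate | C=C1CC[C@H]2C(C)(C)[C@@H](O)CC[C@@]2(C)[C@@H]1COS(=O)(=O)C(F)(F)F
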